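## Structural features

- **Skeleton.** The molecule is built on one cyclobutane (ring atoms C1–C4), and four rings are attached to it by single bonds only. C1 and C3 each carry an exocyclic carbonyl that is N-bound to a 5,6-dihydropyridin-2(1H)-one (two imides), and C2 and C4 each carry a 3,4-dimethoxyphenyl group.
- **Connectivity.** The substituents alternate around the ring (head-to-tail, truxillic connectivity), so all four ring bonds are of the same type, CH(aryl)–CH(acyl).
- **Configuration.** The SMILES places the C1 acyl and the C2 aryl on one face and the C3 acyl and the C4 aryl on the other. This gives four contiguous stereocentres in the cis,trans,cis (1α,2α,3β,4β, α-truxillic) pattern, with the acyls mutually trans and the aryls mutually trans.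
- **Symmetry.** This array has an inversion centre at the ring centroid, so the compound is achiral. The stereochemical task is to make one of the five head-to-tail diastereomers, not one enantiomer.
- **Fragile groups.** These are the two imides (acyl donors towards hydroxide, alkoxides and amines), their conjugated C=C bonds (Michael acceptors and chromophores), the acidic C1–H and C3–H, and the oxidisable dimethoxyarenes.
- **Real difficulty.** Connectivity (head-to-tail) and relative configuration must be controlled together, and the configuration is not the all-trans thermodynamic one, so equilibration cannot reach it.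
- **Feature exploited by the key step.** Each aryl-bearing carbon is cis to exactly one neighbouring carbonyl (C2 aryl/C1 C=O, C4 aryl/C3 C=O), and the inversion centre interchanges these two cis pairs. Each carbonyl can therefore steer a metal to the C–H bond on its own face of an adjacent CH2, and both halves can be built at once.

## Logic of the disconnections

**14 to 10 and 11.** The two exocyclic imide N–C(=O) bonds are cut. They are the most fragile bonds of the target, so they are made last. Their removal deletes both Michael acceptors and reduces the problem to the ring core 10 plus two equivalents of commercial 11. The forward step must be a double N-acylation (through 12 and 13) that is fast at low temperature and free of amine base, so that C1–H and C3–H are not exchanged.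

**10 to 8 to 7.** The two carboxyl C–OH bonds are traced back to amide C–N bonds to a bidentate auxiliary. The skeleton does not become simpler here. These two steps are the price of having a director in the key step. The forward steps must first loosen a robust secondary amide (8) and then cleave it with a small, weakly basic nucleophile (through 9) that does not enolise C1 or C3.

**7 to 4 and 5 (key disconnection).**
- The bonds cut are C2–C(aryl) and C4–C(aryl), one on each face of the ring.
- The cut is made there because each of these bonds is cis to one auxiliary-bearing carbonyl, so each can be formed by that carbonyl's own directed C–H metalation.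
- In one sentence: twofold amide-directed C(sp3)–H arylation of 4 with 5. That sentence does not describe a cinnamate photodimerisation.
- The gain is large. A tetrasubstituted ring with four stereocentres and a regiochemical problem goes back to a 1,3-disubstituted ring with a single cis/trans element and two CH2 groups, plus a commercial aryl iodide. Head-to-tail connectivity is built in, because only C2 and C4 carry hydrogen to replace.
- The demand is that each director acts once. After the first event (6), the second arylation must be steered by the unused C3 director to the lower face of C4, not by the used C1 director to the upper face.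

**4 to 1 and 2.** The two amide C–N bonds are cut, which leads to commercial 1 and two equivalents of commercial 2. The forward step (through 3) must not epimerise the trans-1,3 relation, which is the less stable one in a 1,3-disubstituted cyclobutane.

## Other disconnections considered

**Alternative 1:** the first that comes to mind.
- *Cut:* C1–C2 and C3–C4, the two bonds between the monomer halves.
- *Forward key step:* head-to-tail [2+2] photodimerisation of (E)-1-[3-(3,4-dimethoxyphenyl)acryloyl]-5,6-dihydropyridin-2(1H)-one A1, a copy of the presumed biosynthesis.
- *Grounds for preferring the chosen plan:*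
  - It is the shortest plan on paper, but nothing in A1 enforces the antiparallel head-to-tail pairing.
  - In solution the excited cinnamoyl unit should relax by E/Z isomerisation faster than it meets a partner.
  - The ring enone of A1 is a second C=C that can cycloadd.
  - In a crystal the outcome is fixed by a packing that cannot be designed from the structure.
  - It is also the plan that most chemists would draw first, so it fails the first test. The chosen plan replaces packing control by a bonded director.

**Alternative 2:**
- *Cut:* one ring bond, C1–C4, with an NH inserted.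
- *Forward key step:* N-amination of dimethyl (2,3-cis, 3,4-trans, 4,5-cis)-3,5-bis(3,4-dimethoxyphenyl)pyrrolidine-2,4-dicarboxylate A2 to a 1,1-diazene, loss of N2, and collapse of the 1,4-biradical (contractive cyclobutane synthesis).
- *Grounds for preferring the chosen plan:*
  - A2 needs a 2,5-trans arrangement, whereas a metal-templated endo [3+2] cycloaddition of an azomethine ylide to a cinnamate is expected to deliver 2,5-cis. That leads to the diastereomer with cis acyl groups.
  - The biradical would be stabilised at both ends (donor-benzylic and α-ester). Bond rotation and β-scission to two cinnamates should therefore compete with closure.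
  - A centrosymmetric target would be made from an unsymmetrical chiral precursor, which costs steps.

**Alternative 3:**
- *Cut:* the same C2–aryl and C4–aryl bonds, but traced back to carboxyl groups.
- *Forward key step:* commercial cis,trans,cis-cyclobutane-1,2,3,4-tetracarboxylic dianhydride A3 already has the up,up,down,down pattern. It would be opened with methanol and converted to the bis(N-hydroxyphthalimide) ester A4, followed by a double nickel-catalysed decarboxylative arylation.
- *Grounds for preferring the chosen plan:*
  - Opening of A3 has no bias between the 1,3- and the 1,2-diester.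
  - Each cyclobutyl radical from A4 is flanked by one ester on each face, so aryl capture has no facial control and the aryl cis/trans relation would be left to chance.
  - A concerted metalation with retention, as in the chosen plan, transmits the configuration instead of erasing it.

Key step: step 2

Assumption: the SMILES encodes the centrosymmetric (1α,2α,3β,4β) diastereomer, which is achiral, so "single enantiomer" is taken to mean this single meso diastereomer and no absolute stereocontrol is planned; 1 is taken to be purchasable as the pure trans isomer.

## Steps

Step 1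
Reactants: 1 trans-cyclobutane-1,3-dicarboxylic acid; 2 8-aminoquinoline (2.1 equiv)
Product: 4 trans-N1,N3-di(quinolin-8-yl)cyclobutane-1,3-dicarboxamide, via trans-cyclobutane-1,3-dicarbonyl dichloride 3 (not isolated)
Conditions: (COCl)2, cat. DMF, CH2Cl2, 0 °C to rt, concentrate; then 2, pyridine, CH2Cl2, 0 °C to rt; recrystallise
Reagents that add atoms: oxalyl chloride, O=C(Cl)C(=O)Cl (supplies the chlorine of intermediate 3 only)
Why: Acid chloride formation followed by Schotten–Baumann-type amidation of a weakly nucleophilic arylamine. Pyridine is too weak a base to dehydrochlorinate 3 to a ketene, so the trans-1,3 relation of 1 should be carried into 4, and crystallisation should remove any cis isomer.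

Step 2
Reactants: 4 trans-N1,N3-di(quinolin-8-yl)cyclobutane-1,3-dicarboxamide; 5 4-iodo-1,2-dimethoxybenzene (5 equiv)
Product: 7 (1α,2α,3β,4β)-2,4-bis(3,4-dimethoxyphenyl)-N1,N3-di(quinolin-8-yl)cyclobutane-1,3-dicarboxamide, via racemic (1α,2α,3β)-2-(3,4-dimethoxyphenyl)-N1,N3-di(quinolin-8-yl)cyclobutane-1,3-dicarboxamide 6 (not isolated)
Conditions: Pd(OAc)2 (15 mol %), AgOAc (4 equiv), PivOH (30 mol %), (CF3)2CHOH, 90 °C, sealed tube
Reagents that add atoms: none
Why: This is the auxiliary-directed Pd(II)/Pd(IV) β-C(sp3)–H arylation of a cyclobutanecarboxamide, run in two directions on one ring. Each deprotonated amide N and its quinoline N bind Pd(II) as an N,N-chelate, and carboxylate-assisted concerted metalation–deprotonation then cleaves a β-methylene C–H bond to give a five-membered palladacycle that must be cis-fused to the four-membered ring, so only the hydrogen on the face of that carbonyl can be reached. Oxidative addition of 5 gives Pd(IV), C–C reductive elimination proceeds with retention at carbon, and AgOAc removes iodide and returns the Pd(II) carboxylate. All four methylene C–H bonds of 4 are symmetry-equivalent (time-averaged C2h), so the first event can only give racemic 6 with the C2 aryl cis to the C1 carbonyl. In 6 the C3 amide, whose face is still free of aryl groups, should metalate the lower C4–H bond and so place the C4 aryl cis to the C3 carbonyl and trans to the C2 aryl, and both enantiomers of 6 converge on the same centrosymmetric 7. The selectivity needed is that of director C3 over director C1 at C4: a second event from C1 would put Pd(IV) and then an aryl group 1,3-syn to the C2 aryl and build a cis,cis aryl–acyl–aryl triad, and fluorinated-alcohol/pivalate conditions are of the kind that let one director act only once. The reaction should end by itself, because the β-C–H bonds left in 7 are hindered methines that could only give quaternary carbons. No ring of the product is closed; C2 and C4 are new stereocentres controlled by the two cis-fused palladacycles, and C1 and C3 keep the trans relation of 1 because N-metalated amides are poor carbon acids.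

Step 3
Reactants: 7 (1α,2α,3β,4β)-2,4-bis(3,4-dimethoxyphenyl)-N1,N3-di(quinolin-8-yl)cyclobutane-1,3-dicarboxamide
Product: 8 di-tert-butyl [(1α,2α,3β,4β)-2,4-bis(3,4-dimethoxyphenyl)cyclobutane-1,3-dicarbonyl]bis(quinolin-8-ylcarbamate)
Conditions: Boc2O (6 equiv), DMAP, MeCN, 50 °C
Reagents that add atoms: di-tert-butyl dicarbonate, CC(C)(C)OC(=O)OC(=O)OC(C)(C)C
Why: DMAP-catalysed N-tert-butoxycarbonylation of a secondary anilide gives an N-acyl carbamate that is twisted out of amide conjugation and so activated for acyl substitution. The conditions are essentially neutral, so C1–H and C3–H should not exchange.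

Step 4
Reactants: 8 di-tert-butyl [(1α,2α,3β,4β)-2,4-bis(3,4-dimethoxyphenyl)cyclobutane-1,3-dicarbonyl]bis(quinolin-8-ylcarbamate)
Product: 10 (1α,2α,3β,4β)-2,4-bis(3,4-dimethoxyphenyl)cyclobutane-1,3-dicarboxylic acid, via (1α,2α,3β,4β)-2,4-bis(3,4-dimethoxyphenyl)cyclobutane-1,3-dicarboperoxoic acid 9 (not isolated)
Conditions: LiOH·H2O, 30% aq. H2O2, THF/H2O 3:1, 0 °C to rt; aq. Na2SO3; then 1 M HCl
Reagents that add atoms: hydrogen peroxide, OO
Why: Hydroperoxide cleavage of an N-acyl carbamate: the small α-effect nucleophile should attack the twisted ring-acyl carbonyl rather than the carbamate carbonyl, and its low basicity should avoid enolisation at C1/C3. Sulfite reduces the peracid 9 to 10, and the dimethoxyarenes should tolerate the cold, brief exposure.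

Step 5
Reactants: 10 (1α,2α,3β,4β)-2,4-bis(3,4-dimethoxyphenyl)cyclobutane-1,3-dicarboxylic acid; 11 5,6-dihydropyridin-2(1H)-one (2.3 equiv)
Product: 14 1,1'-[(1α,2α,3β,4β)-2,4-bis(3,4-dimethoxyphenyl)cyclobutane-1,3-dicarbonyl]bis(5,6-dihydropyridin-2(1H)-one) (target), via (1α,2α,3β,4β)-2,4-bis(3,4-dimethoxyphenyl)cyclobutane-1,3-dicarbonyl dichloride 12 (not isolated), via lithium 6-oxo-3,6-dihydropyridin-1(2H)-ide 13 (not isolated)
Conditions: 10, (COCl)2, cat. DMF, CH2Cl2, 0 °C to rt, concentrate; separately 11, LiHMDS (2.2 equiv), THF, −78 °C; add 12 in THF, −78 to −30 °C; aq. NH4Cl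
Reagents that add atoms: oxalyl chloride, O=C(Cl)C(=O)Cl (chlorine of intermediate 12 only); lithium bis(trimethylsilyl)amide, [Li+].C[Si](C)(C)[N-][Si](C)(C)C (lithium of intermediate 13 only)
Why: N-acylation of a lactam anion by an acid chloride (imide formation). Pre-formed 13 should be consumed on contact with 12 at low temperature, so no amine base is present that could form a ketene at C1/C3, and no stereocentre is made or touched.

## Compound list

1 | trans-cyclobutane-1,3-dicarboxylic acid | O=C(O)[C@H]1C[C@H](C(=O)O)C1 | starting material
2 | 8-aminoquinoline | Nc1cccc2cccnc12 | starting material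
3 | trans-cyclobutane-1,3-dicarbonyl dichloride | O=C(Cl)[C@H]1C[C@H](C(=O)Cl)C1 | intermediate
4 | trans-N1,N3-di(quinolin-8-yl)cyclobutane-1,3-dicarboxamide | O=C(Nc1cccc2cccnc12)[C@H]1C[C@H](C(=O)Nc2cccc3cccnc23)C1 | intermediate
5 | 4-iodo-1,2-dimethoxybenzene | COc1ccc(I)cc1OC | starting material
6 | (1α,2α,3β)-2-(3,4-dimethoxyphenyl)-N1,N3-di(quinolin-8-yl)cyclobutane-1,3-dicarboxamide (racemic, one enantiomer drawn) | COc1ccc([C@H]2[C@H](C(=O)Nc3cccc4cccnc34)C[C@H]2C(=O)Nc2cccc3cccnc23)cc1OC | intermediate
7 | (1α,2α,3β,4β)-2,4-bis(3,4-dimethoxyphenyl)-N1,N3-di(quinolin-8-yl)cyclobutane-1,3-dicarboxamide | COc1ccc([C@H]2[C@H](C(=O)Nc3cccc4cccnc34)[C@H](c3ccc(OC)c(OC)c3)[C@H]2C(=O)Nc2cccc3cccnc23)cc1OC | intermediate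
8 | di-tert-butyl [(1α,2α,3β,4β)-2,4-bis(3,4-dimethoxyphenyl)cyclobutane-1,3-dicarbonyl]bis(quinolin-8-ylcarbamate) | COc1ccc([C@H]2[C@H](C(=O)N(C(=O)OC(C)(C)C)c3cccc4cccnc34)[C@H](c3ccc(OC)c(OC)c3)[C@H]2C(=O)N(C(=O)OC(C)(C)C)c2cccc3cccnc23)cc1OC | intermediate
9 | (1α,2α,3β,4β)-2,4-bis(3,4-dimethoxyphenyl)cyclobutane-1,3-dicarboperoxoic acid (present as its lithium salt, drawn neutral) | COc1ccc([C@H]2[C@H](C(=O)OO)[C@H](c3ccc(OC)c(OC)c3)[C@H]2C(=O)OO)cc1OC | intermediate
10 | (1α,2α,3β,4β)-2,4-bis(3,4-dimethoxyphenyl)cyclobutane-1,3-dicarboxylic acid | COc1ccc([C@H]2[C@H](C(=O)O)[C@H](c3ccc(OC)c(OC)c3)[C@H]2C(=O)O)cc1OC | intermediate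
11 | 5,6-dihydropyridin-2(1H)-one | O=C1C=CCCN1 | starting material
12 | (1α,2α,3β,4β)-2,4-bis(3,4-dimethoxyphenyl)cyclobutane-1,3-dicarbonyl dichloride | COc1ccc([C@H]2[C@H](C(=O)Cl)[C@H](c3ccc(OC)c(OC)c3)[C@H]2C(=O)Cl)cc1OC | intermediate
13 | lithium 6-oxo-3,6-dihydropyridin-1(2H)-ide | [Li+].O=C1C=CCC[N-]1 | intermediate
14 | 1,1'-[(1α,2α,3β,4β)-2,4-bis(3,4-dimethoxyphenyl)cyclobutane-1,3-dicarbonyl]bis(5,6-dihydropyridin-2(1H)-one) | COc1ccc([C@H]2[C@H](C(=O)N3CCC=CC3=O)[C@H](c3ccc(OC)c(OC)c3)[C@H]2C(=O)N2CCC=CC2=O)cc1OC | target

## Step count and least certain steps

Total step count: 5. Longest linear sequence: 5 (steps 1–5 from 1).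

**Step 2 (key step).**
- *What may go wrong:*
  - The second arylation may be steered by the director that has already acted (the C1 amide) to the upper face of C4. This would erode the aryl trans relation, because a single director of this class is known to be able to arylate both of its β-methylenes.
  - The reaction may stall after the first arylation, because a substrate and product with two bidentate sites can hold palladium in off-cycle bis-chelates.
  - The solubility of 4 may be low.
- *Fallback:* set out from 5. A Mizoroki–Heck reaction with acrylic acid (Pd(OAc)2, Et3N, DMF, 100 °C) should give (E)-3-(3,4-dimethoxyphenyl)acrylic acid F1. Irradiation of F1 as a crystalline powder (λ > 300 nm) should effect the topochemical head-to-tail [2+2] dimerisation, which relies on a centrosymmetric antiparallel packing that has to be secured by choice of polymorph. The route is rejoined at 10.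

**Step 5.**
- *What may go wrong:*
  - Proton exchange at C1/C3 through enolate or ketene formation during the double acylation. No 1,2-steric bias would restore the configuration.
  - Stalling after the first acylation.
  - Acyl transfer from the product imides to excess nucleophile or to water on work-up.
- *Fallback:* set out from 10 and build the lactam rings on the acyl groups instead of attaching them. Coupling with but-3-en-1-amine (EDC, HOBt) should give (1α,2α,3β,4β)-N1,N3-di(but-3-en-1-yl)-2,4-bis(3,4-dimethoxyphenyl)cyclobutane-1,3-dicarboxamide F4. N-Acryloylation (LiHMDS, acryloyl chloride, THF, −78 °C) should give the bis(N-acryloyl-N-but-3-enyl) imide F5. A double ring-closing metathesis (second-generation ruthenium benzylidene catalyst, CH2Cl2, 40 °C) closes both six-membered rings and rejoins the route at 14.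

**Step 3.**
- *What may go wrong:* carbamoylation of one or both amide N–H groups may be incomplete. Each is flanked by a cis aryl group and is tied up in an N–H···N hydrogen bond to the quinoline.
- *Fallback:* set out from 7 and use Lewis-acid alcoholysis instead of N-activation. BF3·OEt2 in MeOH (100 °C, sealed tube) should give dimethyl (1α,2α,3β,4β)-2,4-bis(3,4-dimethoxyphenyl)cyclobutane-1,3-dicarboxylate F2. Me3SnOH (1,2-dichloroethane, 80 °C) should hydrolyse F2 without enolisation, and the route is rejoined at 10.

**Step 4.**
- *What may go wrong:*
  - Hydroperoxide may attack the less hindered carbamate carbonyl. This removes the activating group instead of the auxiliary.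
  - Slow exchange of C1–H/C3–H may occur if the cleavage needs long times at room temperature.
- *Fallback:* set out from 8 and cleave reductively. NaBH4 (THF/EtOH, 0 °C to rt) should give [(1α,2α,3β,4β)-2,4-bis(3,4-dimethoxyphenyl)cyclobutane-1,3-diyl]dimethanol F3. Buffered oxidation of F3 (TEMPO, NaClO2, cat. NaOCl, pH 6.7, MeCN/H2O) rejoins the route at 10.

## Further compounds

F1 | step 2 | (E)-3-(3,4-dimethoxyphenyl)acrylic acid | COc1ccc(/C=C/C(=O)O)cc1OC
F2 | step 3 | dimethyl (1α,2α,3β,4β)-2,4-bis(3,4-dimethoxyphenyl)cyclobutane-1,3-dicarboxylate | COc1ccc([C@H]2[C@H](C(=O)OC)[C@H](c3ccc(OC)c(OC)c3)[C@H]2C(=O)OC)cc1OC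
F3 | step 4 | [(1α,2α,3β,4β)-2,4-bis(3,4-dimethoxyphenyl)cyclobutane-1,3-diyl]dimethanol | COc1ccc([C@H]2[C@H](CO)[C@H](c3ccc(OC)c(OC)c3)[C@H]2CO)cc1OC
F4 | step 5 | (1α,2α,3β,4β)-N1,N3-di(but-3-en-1-yl)-2,4-bis(3,4-dimethoxyphenyl)cyclobutane-1,3-dicarboxamide | COc1ccc([C@H]2[C@H](C(=O)NCCC=C)[C@H](c3ccc(OC)c(OC)c3)[C@H]2C(=O)NCCC=C)cc1OC
F5 | step 5 | (1α,2α,3β,4β)-N1,N3-diacryloyl-N1,N3-di(but-3-en-1-yl)-2,4-bis(3,4-dimethoxyphenyl)cyclobutane-1,3-dicarboxamide | COc1ccc([C@H]2[C@H](C(=O)N(CCC=C)C(=O)C=C)[C@H](c3ccc(OC)c(OC)c3)[C@H]2C(=O)N(CCC=C)C(=O)C=C)cc1OC
A1 | alternative 1 | (E)-1-[3-(3,4-dimethoxyphenyl)acryloyl]-5,6-dihydropyridin-2(1H)-one | COc1ccc(/C=C/C(=O)N2CCC=CC2=O)cc1OC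
A2 | alternative 2 | dimethyl (2,3-cis, 3,4-trans, 4,5-cis)-3,5-bis(3,4-dimethoxyphenyl)pyrrolidine-2,4-dicarboxylate (racemic, one enantiomer drawn) | COC(=O)[C@H]1N[C@H](c2ccc(OC)c(OC)c2)[C@H](C(=O)OC)[C@H]1c1ccc(OC)c(OC)c1
A3 | alternative 3 | cis,trans,cis-cyclobutane-1,2,3,4-tetracarboxylic dianhydride | O=C1OC(=O)[C@H]2[C@@H]1[C@@H]3C(=O)OC(=O)[C@H]23
A4 | alternative 3 | 1,3-bis(1,3-dioxoisoindolin-2-yl) 2,4-dimethyl (1α,2β,3β,4α)-cyclobutane-1,2,3,4-tetracarboxylate | O=C(ON1C(=O)c2ccccc2C1=O)[C@H]1[C@H](C(=O)OC)[C@H](C(=O)ON2C(=O)c3ccccc3C2=O)[C@H]1C(=O)OC
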